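## Retrosynthetic overview

- **Enabling feature:** the only stereocentre, C3 of ring C, sits between two CH2 groups, C2 (on O1) and C4 (on C4a). O1 and C4a are a phenol oxygen and its ortho carbon in ring A, and C4a is also para to the 7-OH. They are therefore the O-nucleophile and the best C-nucleophile of plain resorcinol.
- **Key disconnection:** C2–O1 and C4–C4a are cut together. This gives resorcinol and a 2-aryl C3 1,3-dielectrophile, taken one oxidation level higher as the 2-arylacrolein diethyl acetal. Ring C is the only ring made; rings A and B are bought.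
- **Stereocontrol:** at that oxidation level C3 is alpha to the C2 oxocarbenium ion and is erased and rewritten through the 4H-chromene. One chiral acid can therefore run the annulation and then, with a Hantzsch ester, set (S)-C3 while taking C2 down to CH2.
- **Ring B from syringol:** O-silylation, bromination, gamma-selective prenylboronate coupling (1,1-dimethylallyl group), then ortho-lithiation and Negishi coupling with 2-bromoacrolein diethyl acetal.
- **End game:** desilylation.

Key step: step 6

Assumption: the sense of induction of the chiral acid in step 6 must be found by experiment. The enantiomer of TRIP that proves to deliver the (S)-product is meant.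

## Route

Step 1
Reactants: 1 acrolein diethyl acetal (3,3-diethoxyprop-1-ene)
Product: 3 2-bromo-3,3-diethoxyprop-1-ene, via 2,3-dibromo-1,1-diethoxypropane 2 (not isolated)
Conditions: Br2 (1.0 equiv), CH2Cl2, −20 °C; solvent exchange; t-BuOK (1.05 equiv), THF, 0 °C
Reagents that add atoms: bromine, BrBr
Why: Electrophilic bromine addition to the vinyl group is followed by E2 dehydrobromination, in which the base takes the more acidic C2–H and expels the primary bromide, and one equivalent of base at 0 °C should stop before the second elimination to the alkyne.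

Step 2
Reactants: 4 2,6-dimethoxyphenol (syringol)
Product: 5 (2,6-dimethoxyphenoxy)triisopropylsilane
Conditions: NaH, TIPSCl, DMF, 0 °C to rt
Reagents that add atoms: triisopropylsilyl chloride (TIPSCl), CC(C)[Si](Cl)(C(C)C)C(C)C
Why: O-Silylation of the sodium phenoxide gives a silyl ether that should withstand aqueous base, butyllithium and the weak acid of step 6, and whose oxygen, twisted out of the ring plane between two OMe groups, loses its directing power.

Step 3
Reactants: 5 (2,6-dimethoxyphenoxy)triisopropylsilane
Product: 6 (3-bromo-2,6-dimethoxyphenoxy)triisopropylsilane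
Conditions: NBS (1.0 equiv), MeCN, 0 °C to rt
Reagents that add atoms: N-bromosuccinimide (NBS), O=C1CCC(=O)N1Br
Why: In this electrophilic aromatic bromination C3 is ortho to one OMe and para to the other, whereas C4 is para only to the out-of-plane silyloxy group, which is the pattern known from the 4-bromination of 1,2,3-trialkoxybenzenes.

Step 4
Reactants: 6 (3-bromo-2,6-dimethoxyphenoxy)triisopropylsilane; 7 prenylboronic acid pinacol ester
Product: 8 [2,6-dimethoxy-3-(2-methylbut-3-en-2-yl)phenoxy]triisopropylsilane
Conditions: PdCl2(dtbpf) (3 mol %; dtbpf = 1,1'-bis(di-tert-butylphosphino)ferrocene), K3PO4 (3 equiv), THF/H2O, 60 °C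
Reagents that add atoms: none
Why: In this gamma-selective Suzuki-Miyaura allyl-aryl coupling, SE2' transmetalation places palladium on the tertiary carbon, and the bulky wide-bite-angle ligand should drive reductive elimination before sigma-pi-sigma isomerisation to the primary prenyl complex, so the 1,1-dimethylallyl group results.

Step 5
Reactants: 8 [2,6-dimethoxy-3-(2-methylbut-3-en-2-yl)phenoxy]triisopropylsilane; 3 2-bromo-3,3-diethoxyprop-1-ene
Product: 11 [3-(3,3-diethoxyprop-1-en-2-yl)-2,6-dimethoxy-5-(2-methylbut-3-en-2-yl)phenoxy]triisopropylsilane, via aryllithium 9 (not isolated), via arylzinc chloride 10 (not isolated)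
Conditions: n-BuLi, TMEDA, Et2O, 0 °C to rt; ZnCl2, THF, 0 °C to rt; 3 (1.2 equiv), Pd(OAc)2 (2 mol %), SPhos (4 mol %), 50 °C
Reagents that add atoms: none
Why: Directed ortho-metalation can reach only C5–H, the single C–H next to a methoxy group, and transmetalation to zinc followed by Negishi coupling with the 1,1-disubstituted vinyl bromide tolerates the acetal, the silyl ether and the vinyl group, which has no allylic hydrogen.

Step 6
Reactants: 11 [3-(3,3-diethoxyprop-1-en-2-yl)-2,6-dimethoxy-5-(2-methylbut-3-en-2-yl)phenoxy]triisopropylsilane; 12 resorcinol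
Product: 15 (3S)-3-[2,4-dimethoxy-5-(2-methylbut-3-en-2-yl)-3-(triisopropylsilyloxy)phenyl]chroman-7-ol, via 2-ethoxyisoflavan 13 (not isolated), via isoflav-2-ene 14 (not isolated)
Conditions: 12 (1.5 equiv), TRIP (10 mol %, as the single enantiomer that gives the (S)-product; 3,3'-bis(2,4,6-triisopropylphenyl)-1,1'-binaphthyl-2,2'-diyl hydrogen phosphate), 5 Å MS, ClCH2CH2Cl, 40 °C, Ar; after consumption of 11: Hantzsch ester (diethyl 2,6-dimethyl-1,4-dihydropyridine-3,5-dicarboxylate, 1.3 equiv), 40 °C
Reagents that add atoms: none
Why: Proposed new method: the chiral phosphoric acid ionises the acetal of 11 to a 1-ethoxy-2-arylallyl cation, C4 of resorcinol attacks its CH2 terminus (vinylogous Friedel-Crafts alkylation, C4–C4a bond), and the enol ether so formed is protonated and trapped by the adjacent phenol OH in a 6-exo-trig acetalisation (C2–O1 bond) that closes ring C as 13. The sieves bind the ethanol, 13 collapses to the achiral enol ether 14, and only then is the Hantzsch ester added, since this strong hydride donor would otherwise reduce the open-chain allyl cation before resorcinol can attack it. The acid then protonates C3 of 14 and the chroman-2-ylium phosphate ion pair takes up hydride at C2; because the two enantiomeric cations interconvert through 14, this is a dynamic kinetic resolution in which the chiral phosphate, hydrogen-bonded to the N–H of the dihydropyridine, is the only element that controls C3. The closest known reaction types are the acid-catalysed annulation of phenols with enone or enal acetals to 2-alkoxychromans, the phosphoric acid and Hantzsch ester reductive amination of alpha-aryl aldehydes by dynamic kinetic resolution through imine-enamine exchange, the transfer hydrogenation of 3-substituted quinolines with enantioselective protonation, and the chiral-acid protonation of alpha-aryl enol ethers; what is new is their union and the use of an O-aryl oxocarbenium ion. Site selectivity is secured by the substrate: C4 of resorcinol is ortho/para-activated and less hindered than C2, the only free CH of ring B is walled in by the tert-alkyl group and the side chain, and attack at the acetal carbon instead of the CH2 terminus is harmless because C2 and C4 of the target are both CH2 groups, so that this path runs through the 2H-chromene to the same isoflavan. The isolated vinyl group, the aryl methyl ethers and the TIPS ether are inert to a weak acid and to a hydride donor that reduces only cations.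

Step 7
Reactants: 15 (3S)-3-[2,4-dimethoxy-5-(2-methylbut-3-en-2-yl)-3-(triisopropylsilyloxy)phenyl]chroman-7-ol
Product: 16 (3S)-3-[3-hydroxy-2,4-dimethoxy-5-(2-methylbut-3-en-2-yl)phenyl]chroman-7-ol (target)
Conditions: TBAF, AcOH, THF, 0 °C to rt
Reagents that add atoms: none
Why: Fluoride-induced desilylation is driven by Si–F bond formation, and under buffered conditions it should touch neither the vinyl group nor C3, which carries no acidic hydrogen and cannot epimerise.

## Compound list

1 | acrolein diethyl acetal (3,3-diethoxyprop-1-ene) | C=CC(OCC)OCC | starting material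
2 | 2,3-dibromo-1,1-diethoxypropane (racemic) | CCOC(OCC)C(Br)CBr | intermediate
3 | 2-bromo-3,3-diethoxyprop-1-ene | C=C(Br)C(OCC)OCC | intermediate
4 | 2,6-dimethoxyphenol (syringol) | COc1cccc(OC)c1O | starting material
5 | (2,6-dimethoxyphenoxy)triisopropylsilane | COc1cccc(OC)c1O[Si](C(C)C)(C(C)C)C(C)C | intermediate
6 | (3-bromo-2,6-dimethoxyphenoxy)triisopropylsilane | COc1ccc(Br)c(OC)c1O[Si](C(C)C)(C(C)C)C(C)C | intermediate
7 | prenylboronic acid pinacol ester (4,4,5,5-tetramethyl-2-(3-methylbut-2-en-1-yl)-1,3,2-dioxaborolane) | CC(C)=CCB1OC(C)(C)C(C)(C)O1 | starting material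
8 | [2,6-dimethoxy-3-(2-methylbut-3-en-2-yl)phenoxy]triisopropylsilane | C=CC(C)(C)c1ccc(OC)c(O[Si](C(C)C)(C(C)C)C(C)C)c1OC | intermediate
9 | aryllithium (8 lithiated at C5, ortho to the 6-OMe) | C=CC(C)(C)c1cc([Li])c(OC)c(O[Si](C(C)C)(C(C)C)C(C)C)c1OC | intermediate
10 | arylzinc chloride derived from 9 | C=CC(C)(C)c1cc([Zn]Cl)c(OC)c(O[Si](C(C)C)(C(C)C)C(C)C)c1OC | intermediate
11 | [3-(3,3-diethoxyprop-1-en-2-yl)-2,6-dimethoxy-5-(2-methylbut-3-en-2-yl)phenoxy]triisopropylsilane | C=CC(C)(C)c1cc(C(=C)C(OCC)OCC)c(OC)c(O[Si](C(C)C)(C(C)C)C(C)C)c1OC | intermediate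
12 | resorcinol | Oc1cccc(O)c1 | starting material
13 | 3-[2,4-dimethoxy-5-(2-methylbut-3-en-2-yl)-3-(triisopropylsilyloxy)phenyl]-2-ethoxychroman-7-ol (mixture of stereoisomers) | C=CC(C)(C)c1cc(C2Cc3ccc(O)cc3OC2OCC)c(OC)c(O[Si](C(C)C)(C(C)C)C(C)C)c1OC | intermediate
14 | 3-[2,4-dimethoxy-5-(2-methylbut-3-en-2-yl)-3-(triisopropylsilyloxy)phenyl]-4H-chromen-7-ol | C=CC(C)(C)c1cc(C2=COc3cc(O)ccc3C2)c(OC)c(O[Si](C(C)C)(C(C)C)C(C)C)c1OC | intermediate
15 | (3S)-3-[2,4-dimethoxy-5-(2-methylbut-3-en-2-yl)-3-(triisopropylsilyloxy)phenyl]chroman-7-ol | C=CC(C)(C)c1cc([C@H]2COc3cc(O)ccc3C2)c(OC)c(O[Si](C(C)C)(C(C)C)C(C)C)c1OC | intermediate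
16 | (3S)-3-[3-hydroxy-2,4-dimethoxy-5-(2-methylbut-3-en-2-yl)phenyl]chroman-7-ol | C=CC(C)(C)c1cc([C@H]2COc3cc(O)ccc3C2)c(OC)c(O)c1OC | target

## Step count and risks

Total step count: 7. Longest linear sequence: 6 (steps 2 to 7); step 1 is a one-step side branch.

**Step 6.**
- *What may go wrong:* ionisation of the acetal by the weak chiral acid may be slow. The cyclic oxocarbenium ion may be intercepted by a second resorcinol before the hydride donor is added. Protonation outside the chiral ion pair, or by way of the isomeric 2H-chromene, may erode the facial selectivity at C3.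
- *Fallback (sets out from 11 and 12, returns at 15):* the annulation is run with an achiral acid (p-TsOH, cat., EtOH/CH2Cl2, rt). This is the known phenol/enal-acetal route to 2-alkoxychromans; it still closes both ring C bonds in one operation, and here acetal 13 is isolated. Ionic reduction of 13 with Et3SiH and BF3·OEt2 (CH2Cl2, −78 °C), known for 2-alkoxychromans, should give the racemic silyl-protected isoflavan F1. Preparative chromatography of F1 on a polysaccharide chiral stationary phase, routine for isoflavans, delivers 15 beside the (3R)-enantiomer F2.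

**Step 4.**
- *What may go wrong:* isomerisation of the tertiary allylpalladium species before reductive elimination would lead to linear coupling. Slow oxidative addition into the electron-rich ortho-methoxy bromide and protodeboronation are further risks.
- *Fallback (sets out from 6, returns at 8):* the quaternary carbon is built by enolate arylation instead of allyl transfer. Palladium-catalysed alpha-arylation of methyl isobutyrate (LiNCy2, Pd(dba)2, P(t-Bu)3, toluene, rt) should give the methyl 2-aryl-2-methylpropanoate F3. DIBAL-H (CH2Cl2, −78 °C) takes F3 to the 2-aryl-2-methylpropanal F4. Wittig methylenation (Ph3PCH3Br, t-BuOK, THF) gives 8.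

**Step 5.**
- *What may go wrong:* incomplete metalation next to a methoxy group crowded by the silyl ether, and sluggish coupling of the hindered arylzinc reagent.
- *Fallback (sets out from 8, returns at 11):* electrophilic substitution and carbonyl chemistry replace metalation and cross-coupling. NBS (MeCN, 0 °C) should brominate the one ring position that is ortho and para to the two OMe groups, since that ring is far more electron-rich than the neopentyl-type vinyl group, and give the aryl bromide F5. Bromine-lithium exchange (n-BuLi, THF, −78 °C) and acylation with ethyl diethoxyacetate give the aryl 2,2-diethoxyethanone F6. Wittig methylenation of F6 gives 11.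

## Further compounds

F1 | step 6 | racemic 3-[2,4-dimethoxy-5-(2-methylbut-3-en-2-yl)-3-(triisopropylsilyloxy)phenyl]chroman-7-ol | C=CC(C)(C)c1cc(C2COc3cc(O)ccc3C2)c(OC)c(O[Si](C(C)C)(C(C)C)C(C)C)c1OC
F2 | step 6 | (3R)-3-[2,4-dimethoxy-5-(2-methylbut-3-en-2-yl)-3-(triisopropylsilyloxy)phenyl]chroman-7-ol | C=CC(C)(C)c1cc([C@@H]2COc3cc(O)ccc3C2)c(OC)c(O[Si](C(C)C)(C(C)C)C(C)C)c1OC
F3 | step 4 | methyl 2-[2,4-dimethoxy-3-(triisopropylsilyloxy)phenyl]-2-methylpropanoate | COC(=O)C(C)(C)c1ccc(OC)c(O[Si](C(C)C)(C(C)C)C(C)C)c1OC
F4 | step 4 | 2-[2,4-dimethoxy-3-(triisopropylsilyloxy)phenyl]-2-methylpropanal | O=CC(C)(C)c1ccc(OC)c(O[Si](C(C)C)(C(C)C)C(C)C)c1OC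
F5 | step 5 | [3-bromo-2,6-dimethoxy-5-(2-methylbut-3-en-2-yl)phenoxy]triisopropylsilane | C=CC(C)(C)c1cc(Br)c(OC)c(O[Si](C(C)C)(C(C)C)C(C)C)c1OC
F6 | step 5 | 1-[2,4-dimethoxy-5-(2-methylbut-3-en-2-yl)-3-(triisopropylsilyloxy)phenyl]-2,2-diethoxyethan-1-one | C=CC(C)(C)c1cc(C(=O)C(OCC)OCC)c(OC)c(O[Si](C(C)C)(C(C)C)C(C)C)c1OC
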